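The route is built on the C2–C1' disconnection. In the pyran ring, C2 bears four non-hydrogen substituents (O1, CH3, C3, C1') and sits two bonds from C4. Oxidising C4 to a ketone and C2–C3 to an alkene on paper gives a planar 4H-chromen-4-one in which C2 is the electrophilic, prochiral terminus of an enone and in which the benzene ring, O1 and both ring methyl groups are already in place. Copper-catalysed asymmetric 1,4-addition of the whole C16 side chain as its Grignard reagent then makes the bond and the stereocentre together. The acceptor carries a 6-pivaloyloxy group, which sharpens the electrophilicity of C2 and is shed in the hydride step that removes the C4 oxygen.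

Key step: step 9

Remark: CIP analysis of the target gives 2R, 4'R, 8'S. C8' is S only because the C11'=C12' bond raises the rank of C9'; its geometry is that of the natural tocopherols. (R)-Citronellyl bromide supplies C8' and (S)-3-bromo-2-methylpropan-1-ol supplies C4' with exactly these configurations, so no structure needs correction.

Assumption: the antipode of the ferrocenyl diphosphine written in step 9 is taken to deliver the alkyl group to the Re face of C2. If a trial with a simple alkylmagnesium bromide shows the opposite sense, the mirror-image ligand is used and nothing else changes.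

Step 1
Reactants: 1 4-methoxy-2-methylphenol
Product: 3 1-(2-hydroxy-5-methoxy-3-methylphenyl)ethan-1-one, via aryl acetate 2 (not isolated)
Conditions: Ac2O (1.05 equiv), BF3·OEt2 (3 equiv), 25 → 110 °C; then H2O, 60 °C
Reagents that add atoms: acetic anhydride, CC(=O)OC(C)=O
Why: O-acetylation is followed in the same flask by a BF3-promoted Fries rearrangement in which the acetyl group can only settle at the one free ortho carbon (the para position is blocked by OMe, the other ortho position by CH3), and BF3 leaves the aryl methyl ether intact.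

Step 2
Reactants: 3 1-(2-hydroxy-5-methoxy-3-methylphenyl)ethan-1-one
Product: 6 6-hydroxy-2,8-dimethyl-4H-chromen-4-one, via 1,3-diketone 4 (not isolated), via 6-methoxy-2,8-dimethylchromone 5 (not isolated)
Conditions: NaH (4 equiv), EtOAc (6 equiv), THF, 65 °C; then 48% aq. HBr, AcOH, 115 °C
Reagents that add atoms: ethyl acetate, CCOC(C)=O
Why: Claisen condensation of the phenoxide-enolate of 3 with ethyl acetate gives the 1,3-diketone, acid cyclodehydrates it to the γ-pyrone, and hot HBr then cleaves the aryl methyl ether by bromide attack at the methyl group while the acid-stable chromone ring survives.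

Step 3
Reactants: 6 6-hydroxy-2,8-dimethyl-4H-chromen-4-one
Product: 7 2,8-dimethyl-4-oxo-4H-chromen-6-yl 2,2-dimethylpropanoate (pivalate)
Conditions: t-BuCOCl (1.2 equiv), Et3N, DMAP (cat.), CH2Cl2, 0 → 25 °C
Reagents that add atoms: pivaloyl chloride, CC(C)(C)C(=O)Cl
Why: DMAP-catalysed O-acylation of the phenol, the only nucleophilic site, installs a hindered ester that should resist a Grignard reagent at −78 °C, withdraws electron density from the ring position para to O1 and is removed by hydride at the end.

Step 4
Reactants: 8 (R)-citronellyl bromide, (6R)-8-bromo-2,6-dimethyloct-2-ene; 9 (S)-3-bromo-2-methylpropan-1-ol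
Product: 12 (2R,6S)-2,6,10-trimethylundec-9-en-1-ol, via citronellylmagnesium bromide 10 (not isolated), via chloromagnesium bromoalkoxide 11 (not isolated)
Conditions: 8 (1.3 equiv), Mg, THF, 45 °C; 9, i-PrMgCl (1.0 equiv), THF, −40 °C; combine, Li2CuCl4 (3 mol %), −40 → 0 °C; then H2O
Reagents that add atoms: none
Why: Copper-catalysed sp3–sp3 cross-coupling of the Kochi type, in which the cuprate formed from 10 displaces the primary bromide of 11 while the hydroxyl group is masked as an unreactive magnesium alkoxide; neither stereocentre is a reacting carbon, so C2 and C6 of 12 carry the configurations needed for C4' and C8' of the target.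

Step 5
Reactants: 12 (2R,6S)-2,6,10-trimethylundec-9-en-1-ol
Product: 13 (6S,10R)-11-bromo-2,6,10-trimethylundec-2-ene
Conditions: PPh3, CBr4, CH2Cl2, 0 °C
Reagents that add atoms: tetrabromomethane, BrC(Br)(Br)Br
Why: Appel reaction, in which the primary alcohol is activated as an alkoxyphosphonium ion and displaced by bromide under neutral conditions that leave the trisubstituted alkene and the adjacent stereocentre untouched.

Step 6
Reactants: 13 (6S,10R)-11-bromo-2,6,10-trimethylundec-2-ene; 14 oxirane
Product: 16 (4R,8S)-4,8,12-trimethyltridec-11-en-1-ol, via C13 alkylmagnesium bromide 15 (not isolated)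
Conditions: Mg, THF, 45 °C; then 14 (2 equiv, THF solution), CuI (10 mol %), −30 → 0 °C; then H2O
Reagents that add atoms: none
Why: Copper-catalysed ring opening of oxirane by the primary Grignard reagent adds the two carbons that become C2' and C1'; CuI and low temperature suppress bromohydrin formation, and the stereocentre β to magnesium is configurationally stable.

Step 7
Reactants: 16 (4R,8S)-4,8,12-trimethyltridec-11-en-1-ol
Product: 17 (6S,10R)-13-bromo-2,6,10-trimethyltridec-2-ene
Conditions: PPh3, CBr4, CH2Cl2, 0 °C
Reagents that add atoms: tetrabromomethane, BrC(Br)(Br)Br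
Why: A second Appel reaction on an unbranched primary alcohol, again neutral and therefore harmless to the alkene and to both stereocentres.

Step 8
Reactants: 17 (6S,10R)-13-bromo-2,6,10-trimethyltridec-2-ene
Product: 18 [(4R,8S)-4,8,12-trimethyltridec-11-en-1-yl]magnesium bromide (titrated Et2O solution, used directly)
Conditions: Mg turnings, I2 (cat.), Et2O, 35 °C
Reagents that add atoms: magnesium, [Mg]
Why: Grignard formation by insertion of magnesium into the primary C–Br bond; the alkene is too far away to cyclise onto the transient radical and both stereocentres are remote from the reacting carbon.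

Step 9
Reactants: 7 2,8-dimethyl-4-oxo-4H-chromen-6-yl pivalate; 18 [(4R,8S)-4,8,12-trimethyltridec-11-en-1-yl]magnesium bromide
Product: 21 (2R)-2,8-dimethyl-4-oxo-2-[(4R,8S)-4,8,12-trimethyltridec-11-en-1-yl]-3,4-dihydro-2H-chromen-6-yl pivalate, via silyloxybenzopyrylium triflate 19 (not isolated), via silyl enol ether 20 (not isolated)
Conditions: Me3SiOTf (1.3 equiv), CH2Cl2, 0 °C; then CuBr·SMe2 (5 mol %), (R)-1-[(Sp)-2-(dicyclohexylphosphino)ferrocenyl]ethyldiphenylphosphine (6 mol %), t-BuOMe/CH2Cl2, −78 °C, 18 (1.4 equiv in Et2O) added over 4 h; then 1 M aq. HCl, THF, 0 °C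
Reagents that add atoms: none
Why: Proposed new method: Me3SiOTf silylates the C4 carbonyl oxygen of 7 to give the 4-silyloxybenzopyrylium ion 19, the alkyl group of 18 passes from magnesium to the monovalent copper–diphosphine complex, and this complex binds C2=C3, adds oxidatively at C2 to a trivalent copper alkyl and eliminates reductively to form C2–C1' and leave the neutral silyl enol ether 20, which cold acid hydrolyses to 21. The closest known reaction types are copper/ferrocenyl diphosphine-catalysed asymmetric 1,4-additions of alkylmagnesium bromides to chromones unsubstituted at C2 and Lewis-acid-assisted copper-catalysed additions to β-substituted cyclic enones that create fully substituted carbons; a 2-methylchromone has not been shown to react in this way. No ring is closed. C2 is the only new stereocentre and is controlled by the chiral diphosphine alone, which must leave the Re face of C2 (ranking O1 > C3 > CH3) open so that the chain enters there and gives 2R; the C4' and C8' centres and the C11'=C12' alkene are too remote to interfere. The step needs 1,4- instead of 1,2-addition, no attack on the ester, no deprotonation of the C2 methyl group and no loss of configuration: the soft copper alkyl is drawn to the pyrylium C2, the pivalate is hindered and inert at −78 °C, slow addition keeps the free Grignard reagent low, and because the adduct is a silyl enol ether and never a metal enolate, the retro-oxa-Michael ring opening that would racemise C2 has no entry. The acyloxy group para to O1 also pulls electron density away from O1 and so makes C2 more electrophilic than in a 6-methoxy analogue.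

Step 10
Reactants: 21 (2R)-2,8-dimethyl-4-oxo-2-[(4R,8S)-4,8,12-trimethyltridec-11-en-1-yl]-3,4-dihydro-2H-chromen-6-yl pivalate
Product: 22 (2R)-2,8-dimethyl-2-[(4R,8S)-4,8,12-trimethyltridec-11-en-1-yl]-3,4-dihydro-2H-chromen-6-ol (target)
Conditions: LiAlH4 (3 equiv), Et2O, 0 °C; then AlCl3 (3 equiv), 0 → 35 °C; then H2O, 0 °C
Reagents that add atoms: none
Why: Mixed-hydride (LiAlH4/AlCl3) hydrogenolysis of an aryl ketone, in which hydride first reduces the ketone and cleaves the pivalate, and the chloroalanes then ionise the benzylic C4–O bond to a cation stabilised by O1 and deliver hydride to it, while the isolated alkene and the C2–O1 ether are not touched.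

Compound list
1 | 4-methoxy-2-methylphenol | Cc1cc(OC)ccc1O | starting material
2 | 4-methoxy-2-methylphenyl acetate | CC(=O)Oc1ccc(OC)cc1C | intermediate
3 | 1-(2-hydroxy-5-methoxy-3-methylphenyl)ethan-1-one | CC(=O)c1cc(OC)cc(C)c1O | intermediate
4 | 1-(2-hydroxy-5-methoxy-3-methylphenyl)butane-1,3-dione | CC(=O)CC(=O)c1cc(OC)cc(C)c1O | intermediate
5 | 6-methoxy-2,8-dimethyl-4H-chromen-4-one | Cc1cc(=O)c2cc(OC)cc(C)c2o1 | intermediate
6 | 6-hydroxy-2,8-dimethyl-4H-chromen-4-one | Cc1cc(=O)c2cc(O)cc(C)c2o1 | intermediate
7 | 2,8-dimethyl-4-oxo-4H-chromen-6-yl 2,2-dimethylpropanoate | Cc1cc(=O)c2cc(OC(=O)C(C)(C)C)cc(C)c2o1 | intermediate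
8 | (R)-citronellyl bromide, (6R)-8-bromo-2,6-dimethyloct-2-ene | C[C@H](CCC=C(C)C)CCBr | starting material
9 | (S)-3-bromo-2-methylpropan-1-ol | OC[C@H](C)CBr | starting material
10 | [(3R)-3,7-dimethyloct-6-en-1-yl]magnesium bromide | C[C@H](CCC=C(C)C)CC[Mg]Br | intermediate
11 | chloromagnesium (2S)-3-bromo-2-methylpropan-1-olate | Cl[Mg]OC[C@H](C)CBr | intermediate
12 | (2R,6S)-2,6,10-trimethylundec-9-en-1-ol | CC(C)=CCC[C@@H](C)CCC[C@@H](C)CO | intermediate
13 | (6S,10R)-11-bromo-2,6,10-trimethylundec-2-ene | CC(C)=CCC[C@@H](C)CCC[C@@H](C)CBr | intermediate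
14 | oxirane | C1CO1 | starting material
15 | [(2R,6S)-2,6,10-trimethylundec-9-en-1-yl]magnesium bromide | CC(C)=CCC[C@@H](C)CCC[C@@H](C)C[Mg]Br | intermediate
16 | (4R,8S)-4,8,12-trimethyltridec-11-en-1-ol | CC(C)=CCC[C@@H](C)CCC[C@@H](C)CCCO | intermediate
17 | (6S,10R)-13-bromo-2,6,10-trimethyltridec-2-ene | CC(C)=CCC[C@@H](C)CCC[C@@H](C)CCCBr | intermediate
18 | [(4R,8S)-4,8,12-trimethyltridec-11-en-1-yl]magnesium bromide | CC(C)=CCC[C@@H](C)CCC[C@@H](C)CCC[Mg]Br | intermediate
19 | 2,8-dimethyl-6-(pivaloyloxy)-4-(trimethylsilyloxy)chromenylium trifluoromethanesulfonate | Cc1cc(O[Si](C)(C)C)c2cc(OC(=O)C(C)(C)C)cc(C)c2[o+]1.[O-]S(=O)(=O)C(F)(F)F | intermediate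
20 | (2R)-2,8-dimethyl-2-[(4R,8S)-4,8,12-trimethyltridec-11-en-1-yl]-4-(trimethylsilyloxy)-2H-chromen-6-yl 2,2-dimethylpropanoate | CC(C)=CCC[C@@H](C)CCC[C@@H](C)CCC[C@]1(C)C=C(O[Si](C)(C)C)c2cc(OC(=O)C(C)(C)C)cc(C)c2O1 | intermediate
21 | (2R)-2,8-dimethyl-4-oxo-2-[(4R,8S)-4,8,12-trimethyltridec-11-en-1-yl]-3,4-dihydro-2H-chromen-6-yl 2,2-dimethylpropanoate | CC(C)=CCC[C@@H](C)CCC[C@@H](C)CCC[C@]1(C)CC(=O)c2cc(OC(=O)C(C)(C)C)cc(C)c2O1 | intermediate
22 | (2R)-2,8-dimethyl-2-[(4R,8S)-4,8,12-trimethyltridec-11-en-1-yl]-3,4-dihydro-2H-chromen-6-ol | CC(C)=CCC[C@@H](C)CCC[C@@H](C)CCC[C@]1(C)CCc2cc(O)cc(C)c2O1 | target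

Total step count: 10 steps.
Longest linear sequence: 7 steps (steps 4 to 10, from 8 to 22). The arene branch (steps 1 to 3) joins at step 9.

Steps most likely to fail

Step 9. The copper-bound alkyl group may fail to add to the hindered, weakly electrophilic C2, with deprotonation of the C2 methyl group or attack on the pivalate taking over. Uncatalysed addition of the Grignard reagent to the pyrylium ion may also erode face selectivity. The fallback sets out from 18 and 3 and comes back to the route at 22. Weinreb ketone synthesis of 18 with N-methoxy-N-methylacetamide (THF, 0 °C) should give the methyl ketone (6R,10S)-6,10,14-trimethylpentadec-13-en-2-one F1. Kabbe condensation of F1 with 3 (pyrrolidine, toluene, reflux, water removal) builds the pyranone ring by aldol condensation and oxa-Michael closure. It should give 6-methoxy-2,8-dimethyl-2-[(4R,8S)-4,8,12-trimethyltridec-11-en-1-yl]chroman-4-one F2 as both C2 epimers, because this closure sets C2 without control. The epimers are therefore separated by preparative chromatography on a chiral stationary phase to give (2R)-6-methoxy-2,8-dimethyl-2-[(4R,8S)-4,8,12-trimethyltridec-11-en-1-yl]chroman-4-one F3. The 2S epimer is re-equilibrated with pyrrolidine (retro-oxa-Michael and reclosure) and recycled. LiAlH4/AlCl3 in Et2O then reduces C4 to CH2 and should give (2R)-6-methoxy-2,8-dimethyl-2-[(4R,8S)-4,8,12-trimethyltridec-11-en-1-yl]chromane F4. NaSEt in DMF at 140 °C cleaves the methyl ether to give 22.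

Step 10. The benzylic cation at C4 may lose a proton from C3 instead of accepting hydride, which is elimination to the 2H-chromene. The Lewis acid may also open the C2–O1 bond and erode C2. The fallback sets out from 21 and comes back at 22. NaBH4 (MeOH/THF, 0 °C) should reduce the ketone to (2R)-4-hydroxy-2,8-dimethyl-2-[(4R,8S)-4,8,12-trimethyltridec-11-en-1-yl]chroman-6-yl pivalate F5 as both C4 epimers. Catalytic TsOH in toluene at 60 °C, with light excluded, should dehydrate it to (2R)-2,8-dimethyl-2-[(4R,8S)-4,8,12-trimethyltridec-11-en-1-yl]-2H-chromen-6-yl pivalate F6. Diimide generated from TsNHNH2 and NaOAc (DME/H2O, 85 °C) should saturate only the disubstituted, conjugated C3=C4 bond and give (2R)-2,8-dimethyl-2-[(4R,8S)-4,8,12-trimethyltridec-11-en-1-yl]chroman-6-yl pivalate F7. LiAlH4 (THF, 0 °C) then removes the pivaloyl group to give 22.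

Step 4. Displacement at the β-branched bromide of the magnesium alkoxide may be slow, so that homocoupling and reduction of 10 consume the Grignard reagent. The fallback sets out from 9 and 8 and comes back at 12, with the roles of the two partners reversed. TBSCl and imidazole (DMF) should convert 9 into (S)-(3-bromo-2-methylpropoxy)(tert-butyl)dimethylsilane F8. Mg in THF should give [(2S)-3-(tert-butyldimethylsilyloxy)-2-methylpropyl]magnesium bromide F9. This is coupled with the unbranched primary bromide 8 under Li2CuCl4 catalysis (THF, −20 → 0 °C) to give tert-butyldimethyl{[(2R,6S)-2,6,10-trimethylundec-9-en-1-yl]oxy}silane F10. TBAF in THF then frees 12.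

Further compounds
F1 | step 9 | (6R,10S)-6,10,14-trimethylpentadec-13-en-2-one | CC(C)=CCC[C@@H](C)CCC[C@@H](C)CCCC(C)=O
F2 | step 9 | 6-methoxy-2,8-dimethyl-2-[(4R,8S)-4,8,12-trimethyltridec-11-en-1-yl]chroman-4-one, both C2 epimers | CC(C)=CCC[C@@H](C)CCC[C@@H](C)CCCC1(C)CC(=O)c2cc(OC)cc(C)c2O1
F3 | step 9 | (2R)-6-methoxy-2,8-dimethyl-2-[(4R,8S)-4,8,12-trimethyltridec-11-en-1-yl]chroman-4-one | CC(C)=CCC[C@@H](C)CCC[C@@H](C)CCC[C@]1(C)CC(=O)c2cc(OC)cc(C)c2O1
F4 | step 9 | (2R)-6-methoxy-2,8-dimethyl-2-[(4R,8S)-4,8,12-trimethyltridec-11-en-1-yl]chromane | CC(C)=CCC[C@@H](C)CCC[C@@H](C)CCC[C@]1(C)CCc2cc(OC)cc(C)c2O1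
F5 | step 10 | (2R)-4-hydroxy-2,8-dimethyl-2-[(4R,8S)-4,8,12-trimethyltridec-11-en-1-yl]chroman-6-yl 2,2-dimethylpropanoate, both C4 epimers | CC(C)=CCC[C@@H](C)CCC[C@@H](C)CCC[C@]1(C)CC(O)c2cc(OC(=O)C(C)(C)C)cc(C)c2O1
F6 | step 10 | (2R)-2,8-dimethyl-2-[(4R,8S)-4,8,12-trimethyltridec-11-en-1-yl]-2H-chromen-6-yl 2,2-dimethylpropanoate | CC(C)=CCC[C@@H](C)CCC[C@@H](C)CCC[C@]1(C)C=Cc2cc(OC(=O)C(C)(C)C)cc(C)c2O1
F7 | step 10 | (2R)-2,8-dimethyl-2-[(4R,8S)-4,8,12-trimethyltridec-11-en-1-yl]chroman-6-yl 2,2-dimethylpropanoate | CC(C)=CCC[C@@H](C)CCC[C@@H](C)CCC[C@]1(C)CCc2cc(OC(=O)C(C)(C)C)cc(C)c2O1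
F8 | step 4 | (S)-(3-bromo-2-methylpropoxy)(tert-butyl)dimethylsilane | CC(C)(C)[Si](C)(C)OC[C@H](C)CBr
F9 | step 4 | [(2S)-3-(tert-butyldimethylsilyloxy)-2-methylpropyl]magnesium bromide | CC(C)(C)[Si](C)(C)OC[C@H](C)C[Mg]Br
F10 | step 4 | tert-butyldimethyl{[(2R,6S)-2,6,10-trimethylundec-9-en-1-yl]oxy}silane | CC(C)=CCC[C@@H](C)CCC[C@@H](C)CO[Si](C)(C)C(C)(C)C
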